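**Retrosynthetic overview**
1. Target 22 ⇒ cross-metathesis of triene diol 20 with methacrylic acid (C2=C3 and the acid come last).
2. 20 ⇒ Felkin–Anh methyl addition to ketone 18 ⇒ Weinreb acylation of bicyclic ester 9 with a C9 homoallyl Grignard (from hex-5-en-1-yne and ethylene oxide by carboalumination).
3. 9 ⇒ silyl-directed Cloke–Wilson ring expansion (cyclopropane → dihydrofuran, proposed new) of the α-silyloxy spirocyclopropane dione 7.
4. 7 ⇒ asymmetric α-hydroxylation of spirodione ester 4 ⇒ asymmetric cyclopropanation of methyl acrylate with 2-diazocyclohexane-1,3-dione.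
5. Ring order: the carbocycle is bought as cyclohexane-1,3-dione; the cyclopropane is formed in step 2; the dihydrofuran is formed from it by ring expansion in step 4.

Assumption: the antipodes of the cobalt catalyst (step 2) and of the oxaziridine (step 3) are those that give the configurations drawn; the sense is checked on a pilot run and the other antipode is used if needed.

**Step 1**
Reactants: 1 cyclohexane-1,3-dione
Product: 2 2-diazocyclohexane-1,3-dione
Conditions: 4-acetamidobenzenesulfonyl azide, Et3N, MeCN, 0 °C → rt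
Reagents that add atoms: 4-acetamidobenzenesulfonyl azide, CC(=O)Nc1ccc(cc1)S(=O)(=O)N=[N+]=[N-]
Why: Regitz diazo transfer to the doubly activated C2–H of the 1,3-dione; no stereocentre is formed.

**Step 2**
Reactants: 2 2-diazocyclohexane-1,3-dione; 3 methyl acrylate
Product: 4 methyl (1R)-4,8-dioxospiro[2.5]octane-1-carboxylate
Conditions: 3 (3 equiv), chiral D2-symmetric amidoporphyrin cobalt(II) complex (2 mol %), PhCl, 40 °C
Reagents that add atoms: none
Why: Asymmetric Co(II)-metalloradical cyclopropanation: the α-cobalt(III)-alkyl radical from the acceptor/acceptor diazo compound adds to the electron-poor acrylate and closes by 3-exo radical substitution inside the chiral porphyrin pocket, which sets C1 as R. The cyclopropane also keeps the ester α-position non-enolisable in step 3.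

**Step 3**
Reactants: 4 methyl (1R)-4,8-dioxospiro[2.5]octane-1-carboxylate
Product: 7 methyl (1R,5R)-4,8-dioxo-5-[(triethylsilyl)oxy]spiro[2.5]octane-1-carboxylate (both C3 epimers), via lithium enolate 5 (not isolated), via lithium alkoxide 6 (not isolated)
Conditions: LiHMDS (1.05 equiv), THF, −78 °C; (+)-[(8,8-dichlorocamphoryl)sulfonyl]oxaziridine, −78 °C; then Et3SiCl, imidazole, −78 → 0 °C
Reagents that add atoms: (+)-[(8,8-dichlorocamphoryl)sulfonyl]oxaziridine, CC1(C)C2CCC13CS(=O)(=O)N4OC34C2(Cl)Cl; chlorotriethylsilane, CC[Si](Cl)(CC)CC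
Why: Kinetic mono-enolate formation (only the ring CH2 groups are acidic) and Davis oxidation with the chiral N-sulfonyloxaziridine set the carbinol centre as R under reagent control. Either ketone may enolise, because the two products differ only at the spiro carbon, which is destroyed in step 4.

**Step 4**
Reactants: 7 methyl (1R,5R)-4,8-dioxo-5-[(triethylsilyl)oxy]spiro[2.5]octane-1-carboxylate
Product: 9 methyl (2S,7R)-4-oxo-7-[(triethylsilyl)oxy]-2,3,4,5,6,7-hexahydro-1-benzofuran-2-carboxylate, via iodo silyl enol ether 8 (not isolated)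
Conditions: Et3SiOTf (20 mol %), n-Bu4NI (20 mol %), 2,6-di-tert-butyl-4-methylpyridine (10 mol %), CH2Cl2, −40 → 0 °C; aq. NaHCO3
Reagents that add atoms: none
Why: Proposed new method: a silyl-iodide-relayed, regiodirected Cloke–Wilson ring expansion. Et3SiI made in situ should silylate the more basic and less shielded C8 carbonyl (the C4 carbonyl is deactivated and screened by the adjacent OSiEt3). Iodide then opens the C1–C3 bond at the ester-bearing carbon (SN2 α to the ester, inversion) to give 8. Only the free carbonyl oxygen next to the silyloxy carbon can close on the α-iodo ester (second inversion, so net retention: 1R becomes 2S), and iodide takes the silyl group off again to turn the catalyst over. This puts the ring oxygen next to C7–O, the opposite of what enolate O-alkylation would give. The closest known reactions are the halide- or Lewis-acid-promoted Cloke–Wilson rearrangement of 1,1-diacylcyclopropanes and the Me3SiI homoconjugate opening of cyclopropyl ketones.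

**Step 5**
Reactants: 10 hex-5-en-1-yne; 11 ethylene oxide
Product: 14 (3E)-4-methylocta-3,7-dien-1-ol, via alkenylalane 12 (not isolated), via lithium alanate 13 (not isolated)
Conditions: Me3Al, Cp2ZrCl2 (20 mol %), CH2Cl2, 0 °C → rt; n-BuLi, THF, −78 °C; 11, −78 °C → rt; aq. HCl
Reagents that add atoms: trimethylaluminium, C[Al](C)C
Why: Negishi zirconium-catalysed carboalumination adds Me–Al syn across the terminal alkyne (the alkene is untouched), and the derived alanate opens ethylene oxide with retention, which fixes the E trisubstituted alkene.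

**Step 6**
Reactants: 14 (3E)-4-methylocta-3,7-dien-1-ol
Product: 15 (5E)-8-iodo-5-methylocta-1,5-diene
Conditions: I2, PPh3, imidazole, CH2Cl2, 0 °C → rt
Reagents that add atoms: iodine, II
Why: Appel-type iodination (SN2 at the primary carbinol); the alkenes are inert.

**Step 7**
Reactants: 9 methyl (2S,7R)-4-oxo-7-[(triethylsilyl)oxy]-2,3,4,5,6,7-hexahydro-1-benzofuran-2-carboxylate; 15 (5E)-8-iodo-5-methylocta-1,5-diene
Product: 18 (2S,7R)-2-[(4E)-5-methylnona-4,8-dienoyl]-7-[(triethylsilyl)oxy]-3,5,6,7-tetrahydro-1-benzofuran-4(2H)-one, via Weinreb amide 16 (not isolated), via Grignard reagent 17 (not isolated)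
Conditions: MeNH(OMe)·HCl, i-PrMgCl, THF, −20 °C; then 17 (from 15, Mg, THF, rt), −20 → 0 °C; aq. NH4Cl
Reagents that add atoms: none
Why: Magnesium amide aminolysis of the activated α-alkoxy ester gives the Weinreb amide, whose chelated tetrahedral adduct with the Grignard reagent prevents over-addition (Weinreb ketone synthesis). The vinylogous ester carbonyl is far less electrophilic, and C2 is not touched at low temperature.

**Step 8**
Reactants: 18 (2S,7R)-2-[(4E)-5-methylnona-4,8-dienoyl]-7-[(triethylsilyl)oxy]-3,5,6,7-tetrahydro-1-benzofuran-4(2H)-one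
Product: 20 (2S,7R)-7-hydroxy-2-[(2S,5E)-2-hydroxy-6-methyldeca-5,9-dien-2-yl]-3,5,6,7-tetrahydro-1-benzofuran-4(2H)-one, via triethylsilyl ether 19 (not isolated)
Conditions: MeTi(OiPr)3, THF, −30 → 0 °C; aq. NH4Cl; crude, HF·pyridine, THF, 0 °C
Reagents that add atoms: methyltitanium triisopropoxide, C[Ti](OC(C)C)(OC(C)C)OC(C)C
Why: Felkin–Anh (non-chelating) addition of the methyltitanium reagent: with the C2–O1 bond anti to the incoming methyl and attack past C2–H, the new carbinol centre is S. The reagent leaves the vinylogous ester alone, and buffered fluoride then removes the silyl group without acid that could open the enol ether.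

**Step 9**
Reactants: 20 (2S,7R)-7-hydroxy-2-[(2S,5E)-2-hydroxy-6-methyldeca-5,9-dien-2-yl]-3,5,6,7-tetrahydro-1-benzofuran-4(2H)-one; 21 methacrylic acid
Product: 22 (2E,6E,10S)-10-hydroxy-10-[(2S,7R)-7-hydroxy-4-oxo-2,3,4,5,6,7-hexahydro-1-benzofuran-2-yl]-2,6-dimethylundeca-2,6-dienoic acid
Conditions: 21 (10 equiv), Hoveyda–Grubbs II (5 mol %), CH2Cl2, 40 °C
Reagents that add atoms: none
Why: Olefin cross-metathesis of the terminal alkene with excess methacrylic acid gives the E trisubstituted enoic acid under thermodynamic control; the tri- and tetrasubstituted alkenes do not react.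

**Compound list**
1 | cyclohexane-1,3-dione | O=C1CCCC(=O)C1 | starting material
2 | 2-diazocyclohexane-1,3-dione | [N-]=[N+]=C1C(=O)CCCC1=O | intermediate
3 | methyl acrylate | C=CC(=O)OC | starting material
4 | methyl (1R)-4,8-dioxospiro[2.5]octane-1-carboxylate | COC(=O)[C@@H]1CC12C(=O)CCCC2=O | intermediate
5 | lithium mono-enolate of 4 (not isolated) | [Li+].COC(=O)[C@@H]1CC12C([O-])=CCCC2=O | intermediate
6 | lithium (1R,5R)-1-(methoxycarbonyl)-4,8-dioxospiro[2.5]octan-5-olate (not isolated) | [Li+].COC(=O)[C@@H]1CC12C(=O)[C@H]([O-])CCC2=O | intermediate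
7 | methyl (1R,5R)-4,8-dioxo-5-[(triethylsilyl)oxy]spiro[2.5]octane-1-carboxylate (both C3 epimers) | COC(=O)[C@@H]1CC12C(=O)[C@H](O[Si](CC)(CC)CC)CCC2=O | intermediate
8 | methyl (2R)-2-iodo-3-{(5R)-6-oxo-2,5-bis[(triethylsilyl)oxy]cyclohex-1-en-1-yl}propanoate (not isolated) | COC(=O)[C@H](I)CC1=C(O[Si](CC)(CC)CC)CC[C@@H](O[Si](CC)(CC)CC)C1=O | intermediate
9 | methyl (2S,7R)-4-oxo-7-[(triethylsilyl)oxy]-2,3,4,5,6,7-hexahydro-1-benzofuran-2-carboxylate | COC(=O)[C@@H]1CC2=C(O1)[C@H](O[Si](CC)(CC)CC)CCC2=O | intermediate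
10 | hex-5-en-1-yne | C#CCCC=C | starting material
11 | ethylene oxide | C1CO1 | starting material
12 | dimethyl[(1E)-2-methylhexa-1,5-dien-1-yl]alumane (not isolated) | C[Al](C)/C=C(\C)CCC=C | intermediate
13 | lithium butyl(dimethyl)[(1E)-2-methylhexa-1,5-dien-1-yl]alanate (not isolated) | [Li+].CCCC[Al-](C)(C)/C=C(\C)CCC=C | intermediate
14 | (3E)-4-methylocta-3,7-dien-1-ol | OCC/C=C(\C)CCC=C | intermediate
15 | (5E)-8-iodo-5-methylocta-1,5-diene | ICC/C=C(\C)CCC=C | intermediate
16 | (2S,7R)-N-methoxy-N-methyl-4-oxo-7-[(triethylsilyl)oxy]-2,3,4,5,6,7-hexahydro-1-benzofuran-2-carboxamide (not isolated) | CON(C)C(=O)[C@@H]1CC2=C(O1)[C@H](O[Si](CC)(CC)CC)CCC2=O | intermediate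
17 | iodo[(3E)-4-methylocta-3,7-dien-1-yl]magnesium (not isolated) | I[Mg]CC/C=C(\C)CCC=C | intermediate
18 | (2S,7R)-2-[(4E)-5-methylnona-4,8-dienoyl]-7-[(triethylsilyl)oxy]-3,5,6,7-tetrahydro-1-benzofuran-4(2H)-one | C/C(=C\CCC(=O)[C@@H]1CC2=C(O1)[C@H](O[Si](CC)(CC)CC)CCC2=O)CCC=C | intermediate
19 | (2S,7R)-2-[(2S,5E)-2-hydroxy-6-methyldeca-5,9-dien-2-yl]-7-[(triethylsilyl)oxy]-3,5,6,7-tetrahydro-1-benzofuran-4(2H)-one (not isolated) | C/C(=C\CC[C@](C)(O)[C@@H]1CC2=C(O1)[C@H](O[Si](CC)(CC)CC)CCC2=O)CCC=C | intermediate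
20 | (2S,7R)-7-hydroxy-2-[(2S,5E)-2-hydroxy-6-methyldeca-5,9-dien-2-yl]-3,5,6,7-tetrahydro-1-benzofuran-4(2H)-one | C/C(=C\CC[C@](C)(O)[C@@H]1CC2=C(O1)[C@H](O)CCC2=O)CCC=C | intermediate
21 | methacrylic acid | CC(=C)C(=O)O | starting material
22 | (2E,6E,10S)-10-hydroxy-10-[(2S,7R)-7-hydroxy-4-oxo-2,3,4,5,6,7-hexahydro-1-benzofuran-2-yl]-2,6-dimethylundeca-2,6-dienoic acid | C/C(=C\CC[C@](C)(O)[C@@H]1CC2=C(O1)[C@H](O)CCC2=O)CC/C=C(\C)C(=O)O | target

**Count and risks**
Total step count: 9. Longest linear sequence: 7 (steps 1, 2, 3, 4, 7, 8, 9).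

The three steps most likely to fail:

Step 2 (asymmetric cyclopropanation). The cyclic diazodione is a more stabilised carbene source than those usually used with this catalyst class, so conversion or ee may be poor. Fallback, setting out from 1 and returning at 4: bromination with N-bromosuccinimide gives 2-bromocyclohexane-1,3-dione F1. A K2CO3-mediated Michael-initiated ring closure with 3 (DMF, rt) can only close through carbon and gives the racemic cyclopropane, methyl (1RS)-4,8-dioxospiro[2.5]octane-1-carboxylate F2. Preparative chiral SFC then separates 4 from its enantiomer, methyl (1S)-4,8-dioxospiro[2.5]octane-1-carboxylate F3, which is discarded.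

Step 4 (the proposed new ring expansion). The risks are closure through the wrong oxygen (giving the 5-silyloxy regioisomer) and erosion at C2 by iodide exchange on 8. Fallback by known reactions, setting out from 7 and returning at 9, run stepwise and irreversibly: stoichiometric Me3SiI (CH2Cl2, −78 °C) then cold methanol gives the ring-opened enol, methyl (2R)-3-{(5R)-2-hydroxy-6-oxo-5-[(triethylsilyl)oxy]cyclohex-1-en-1-yl}-2-iodopropanoate F4. Neutral silylation with N-(tert-butyldimethylsilyl)-N-methyltrifluoroacetamide caps the less hindered enol oxygen to give methyl (2R)-3-{(5R)-2-[(tert-butyldimethylsilyl)oxy]-6-oxo-5-[(triethylsilyl)oxy]cyclohex-1-en-1-yl}-2-iodopropanoate F5. AgOTf (CH2Cl2, −20 °C) then closes the ring through the free carbonyl oxygen, and the silyl group is lost on work-up to give 9. Here the silyl group can be made bulkier and the closure cannot revert.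

Step 8 (facial selectivity of the methyl addition). The ring oxygen may not impose clean Felkin–Anh control. Fallback, setting out from 9 and returning at 19: the Weinreb amide 16 is treated with MeMgBr to give the methyl ketone, (2S,7R)-2-acetyl-7-[(triethylsilyl)oxy]-3,5,6,7-tetrahydro-1-benzofuran-4(2H)-one F6. The chain is then added as Grignard reagent 17 (MgBr2·OEt2, CH2Cl2, −78 °C) to give 19, which is desilylated to 20 as before. Because the two substituents now enter in the opposite order, the same facial preference that gave the wrong carbinol in step 8 gives the right one here.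

**Further compounds**
F1 | step 2 | 2-bromocyclohexane-1,3-dione (enol form) | O=C1CCCC(O)=C1Br
F2 | step 2 | methyl (1RS)-4,8-dioxospiro[2.5]octane-1-carboxylate | COC(=O)C1CC12C(=O)CCCC2=O
F3 | step 2 | methyl (1S)-4,8-dioxospiro[2.5]octane-1-carboxylate | COC(=O)[C@H]1CC12C(=O)CCCC2=O
F4 | step 4 | methyl (2R)-3-{(5R)-2-hydroxy-6-oxo-5-[(triethylsilyl)oxy]cyclohex-1-en-1-yl}-2-iodopropanoate | COC(=O)[C@H](I)CC1=C(O)CC[C@@H](O[Si](CC)(CC)CC)C1=O
F5 | step 4 | methyl (2R)-3-{(5R)-2-[(tert-butyldimethylsilyl)oxy]-6-oxo-5-[(triethylsilyl)oxy]cyclohex-1-en-1-yl}-2-iodopropanoate | COC(=O)[C@H](I)CC1=C(O[Si](C)(C)C(C)(C)C)CC[C@@H](O[Si](CC)(CC)CC)C1=O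
F6 | step 8 | (2S,7R)-2-acetyl-7-[(triethylsilyl)oxy]-3,5,6,7-tetrahydro-1-benzofuran-4(2H)-one | CC(=O)[C@@H]1CC2=C(O1)[C@H](O[Si](CC)(CC)CC)CCC2=O
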